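**Retrosynthetic overview**
- Last ring (1,3-dioxan-4-one spiroketal, with A-ring dearomatisation): open the acyloxy ketal C–O bond to a cage carboxylic acid tethered through its tertiary ether oxygen to an alkoxy-p-quinone (intramolecular carboxylate oxa-Michael, then C-protonation).
- Bicyclo[2.2.2]octenone and bridging THF (formed together in one step): retro-Diels–Alder/retro-Claisen to a tetra-oxygenated benzoate with two 1,1-dimethylallyl ethers; a catalytic enantioselective dearomative Claisen/intramolecular Diels–Alder cascade sets all four cage centres.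
- Aryl–O–quinone bond: addition–elimination of a salicylate phenol on a bromoquinone.
- B-ring phenol from 2,3,4-trihydroxybenzoic acid (ester, bis-O-allylation, para-oxidation, silylation); A-ring bromoquinone from 5-bromoresorcinol (chromene annulation, ortho-prenylation, Teuber oxidation).
- Ring order: 2H-pyran → fragment union → THF + bicyclooctene → dioxanone spiroketal.

Assumption: carbonate 9 is purchased (otherwise one extra step from 2-methylbut-3-en-2-ol and Boc2O); both catalyst antipodes are screened in step 9 to find the one that gives the natural cage; the natural configuration at the spiro carbon and its neighbouring CH is the thermodynamically preferred one.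

**Step 1**
Reactants: 1 5-bromoresorcinol; 2 3-methylbut-2-enal (prenal)
Product: 3 7-bromo-2,2-dimethyl-2H-chromen-5-ol
Conditions: EDDA (10 mol %), toluene, 110 °C
Reagents that add atoms: none
Why: Amine-salt-catalysed Knoevenagel-type condensation at the carbon between the two hydroxyls (the usual site for 5-substituted resorcinols) gives an o-quinone methide that closes by oxa-6π electrocyclisation (formal [3+3] chromene annulation); no stereocentre.

**Step 2**
Reactants: 3 7-bromo-2,2-dimethyl-2H-chromen-5-ol; 4 prenyl bromide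
Product: 5 7-bromo-2,2-dimethyl-6-(3-methylbut-2-en-1-yl)-2H-chromen-5-ol
Conditions: NaH (1.1 equiv), toluene, 0 °C; then 4, 0 °C → rt
Reagents that add atoms: none
Why: Ortho-selective C-alkylation of a sodium phenoxide in a non-polar solvent (tight ion pair) at the only free ortho carbon, C6; the O-prenyl ether by-product is separated.

**Step 3**
Reactants: 5 7-bromo-2,2-dimethyl-6-(3-methylbut-2-en-1-yl)-2H-chromen-5-ol
Product: 6 7-bromo-2,2-dimethyl-6-(3-methylbut-2-en-1-yl)-2H-chromene-5,8-dione
Conditions: Fremy's salt (2.5 equiv), KH2PO4, acetone/H2O, rt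
Reagents that add atoms: potassium nitrosodisulfonate (Fremy's salt), [O]N(S(=O)(=O)[O-])S(=O)(=O)[O-].[K+].[K+]
Why: Teuber oxidation of a phenol with a free para position (C8) gives the p-quinone, and the aryl bromide, chromene and prenyl alkenes are inert to this radical oxidant.

**Step 4**
Reactants: 7 2,3,4-trihydroxybenzoic acid
Product: 8 2-(trimethylsilyl)ethyl 2,3,4-trihydroxybenzoate
Conditions: TMSCH2CH2OH (1.2 equiv), PPh3, DIAD, THF, 0 °C → rt
Reagents that add atoms: 2-(trimethylsilyl)ethanol, C[Si](C)(C)CCO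
Why: Mitsunobu esterification is chemoselective for the carboxylic acid over the phenols and installs an ester that fluoride removes later under near-neutral conditions.

**Step 5**
Reactants: 8 2-(trimethylsilyl)ethyl 2,3,4-trihydroxybenzoate; 9 tert-butyl 2-methylbut-3-en-2-yl carbonate (2.3 equiv)
Product: 10 2-(trimethylsilyl)ethyl 2-hydroxy-3,4-bis[(2-methylbut-3-en-2-yl)oxy]benzoate
Conditions: Pd(PPh3)4 (5 mol %), THF, 0–5 °C
Reagents that add atoms: none
Why: Tsuji–Trost O-allylation with the tertiary carbonate gives the branched 1,1-dimethylallyl aryl ethers under kinetic control at the 3- and 4-OH, while the 2-OH hydrogen-bonded to the ester stays free.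

**Step 6**
Reactants: 10 2-(trimethylsilyl)ethyl 2-hydroxy-3,4-bis[(2-methylbut-3-en-2-yl)oxy]benzoate
Product: 12 2-(trimethylsilyl)ethyl 2,5-dihydroxy-3,4-bis[(2-methylbut-3-en-2-yl)oxy]benzoate, via quinone ester 11 (not isolated)
Conditions: Fremy's salt (2.5 equiv), NaH2PO4, acetone/H2O, rt; then Na2S2O4 (aq), EtOAc, rt
Reagents that add atoms: potassium nitrosodisulfonate (Fremy's salt), [O]N(S(=O)(=O)[O-])S(=O)(=O)[O-].[K+].[K+]
Why: Teuber oxidation at the free position para to the salicylate OH gives the ester-substituted p-quinone, which dithionite reduces at once to the air-stable gentisate-type hydroquinone so the electrophilic quinone is never stored.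

**Step 7**
Reactants: 12 2-(trimethylsilyl)ethyl 2,5-dihydroxy-3,4-bis[(2-methylbut-3-en-2-yl)oxy]benzoate
Product: 13 2-(trimethylsilyl)ethyl 5-[(tert-butyldimethylsilyl)oxy]-2-hydroxy-3,4-bis[(2-methylbut-3-en-2-yl)oxy]benzoate
Conditions: TBSCl (1.1 equiv), imidazole, DMF, 0 °C
Reagents that add atoms: tert-butyldimethylsilyl chloride, CC(C)(C)[Si](C)(C)Cl
Why: Chemoselective silylation of the free 5-OH over the 2-OH, which is hydrogen-bonded to and flanked by the ester.

**Step 8**
Reactants: 13 2-(trimethylsilyl)ethyl 5-[(tert-butyldimethylsilyl)oxy]-2-hydroxy-3,4-bis[(2-methylbut-3-en-2-yl)oxy]benzoate; 6 7-bromo-2,2-dimethyl-6-(3-methylbut-2-en-1-yl)-2H-chromene-5,8-dione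
Product: 14 2-(trimethylsilyl)ethyl 5-[(tert-butyldimethylsilyl)oxy]-2-{[2,2-dimethyl-6-(3-methylbut-2-en-1-yl)-5,8-dioxo-5,8-dihydro-2H-chromen-7-yl]oxy}-3,4-bis[(2-methylbut-3-en-2-yl)oxy]benzoate
Conditions: K2CO3 (1.5 equiv), MeCN, 0 °C → rt
Reagents that add atoms: none
Why: Addition–elimination (SNV) of the salicylate phenoxide at the bromine-bearing carbon of the fully substituted quinone, the only electrophilic site open, forges a tetra-ortho-substituted C–O bond under mild conditions that keep the aryl silyl ether and the thermally labile allyl ethers intact.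

**Step 9**
Reactants: 14 2-(trimethylsilyl)ethyl 5-[(tert-butyldimethylsilyl)oxy]-2-{[2,2-dimethyl-6-(3-methylbut-2-en-1-yl)-5,8-dioxo-5,8-dihydro-2H-chromen-7-yl]oxy}-3,4-bis[(2-methylbut-3-en-2-yl)oxy]benzoate
Product: 16 2-(trimethylsilyl)ethyl (1R,3R,6S,7S)-1-[(tert-butyldimethylsilyl)oxy]-7-{[2,2-dimethyl-6-(3-methylbut-2-en-1-yl)-5,8-dioxo-5,8-dihydro-2H-chromen-7-yl]oxy}-5,5-dimethyl-3-(3-methylbut-2-en-1-yl)-2-oxo-4-oxatricyclo[4.3.1.0(3,7)]dec-8-ene-8-carboxylate, via Claisen dienone 15 (not isolated)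
Conditions: N,N'-bis[trans-2-(2-phenylpyrrol-1-yl)cyclohexyl]guanidinium BArF24 (20 mol %, one enantiomer, of the hand that gives 16), PhCF3, 4 Å MS, 50 °C, 48–72 h
Reagents that add atoms: none
Why: Proposed new method: a C2-symmetric chiral guanidinium (dual N–H donor) is proposed to bind the ester-polarised 4-O-(1,1-dimethylallyl) ether oxygen and stabilise the dipolar chair transition state of the dearomative [3,3] shift to C3 on one enantiotopic face, which sets the R quaternary C(prenyl)(O) centre as the first stereocentre; the same catalyst, now hydrogen-bonded to the dienone carbonyl of 15, lowers the diene LUMO for the intramolecular inverse-demand Diels–Alder reaction with the tethered vinyl group, which can only add on the face of the ether tether and so fixes the other three cage centres; because the Claisen step is reversible, both enantiomers of 15 funnel through the faster catalyst-matched cycloaddition; the closest known reactions are hydrogen-bond-donor (guanidinium/urea)-catalysed enantioselective Claisen rearrangements of ester-substituted allyl vinyl ethers and the thermal Claisen/Diels–Alder cascade of catechol bis(1,1-dimethylallyl) ethers to caged Garcinia skeletons.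

**Step 10**
Reactants: 16 2-(trimethylsilyl)ethyl (1R,3R,6S,7S)-cage ester from step 9
Product: 18 CNP0222516.1 (target), via seco acid quinone 17 (not isolated)
Conditions: TBAF (3 equiv), THF, 0 °C → rt; then AcOH (3 equiv), rt
Reagents that add atoms: none
Why: Fluoride removes the TMSE ester (β-elimination) and the bridgehead silyl ether, and the freed carboxylate adds 6-exo to the alkoxy-bearing quinone carbon (intramolecular oxa-Michael, Thiele-type O-addition to a quinone) with C-protonation of the enolate; the spiro carbon (S) and the adjacent CH (S) are both reversible (retro-oxa-Michael, enolisation) and settle with the prenyl group equatorial and trans to the bulky cage ether oxygen.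

**Compound list**
1 | 5-bromoresorcinol | Oc1cc(O)cc(Br)c1 | starting material
2 | 3-methylbut-2-enal (prenal) | CC(C)=CC=O | starting material
3 | 7-bromo-2,2-dimethyl-2H-chromen-5-ol | CC1(C)C=Cc2c(O)cc(Br)cc2O1 | intermediate
4 | 1-bromo-3-methylbut-2-ene (prenyl bromide) | CC(C)=CCBr | starting material
5 | 7-bromo-2,2-dimethyl-6-(3-methylbut-2-en-1-yl)-2H-chromen-5-ol | CC1(C)C=Cc2c(O)c(CC=C(C)C)c(Br)cc2O1 | intermediate
6 | 7-bromo-2,2-dimethyl-6-(3-methylbut-2-en-1-yl)-2H-chromene-5,8-dione | BrC1=C(CC=C(C)C)C(=O)C2=C(OC(C)(C)C=C2)C1=O | intermediate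
7 | 2,3,4-trihydroxybenzoic acid | OC(=O)c1ccc(O)c(O)c1O | starting material
8 | 2-(trimethylsilyl)ethyl 2,3,4-trihydroxybenzoate | C[Si](C)(C)CCOC(=O)c1ccc(O)c(O)c1O | intermediate
9 | tert-butyl 2-methylbut-3-en-2-yl carbonate | C=CC(C)(C)OC(=O)OC(C)(C)C | starting material
10 | 2-(trimethylsilyl)ethyl 2-hydroxy-3,4-bis[(2-methylbut-3-en-2-yl)oxy]benzoate | C[Si](C)(C)CCOC(=O)c1ccc(OC(C)(C)C=C)c(OC(C)(C)C=C)c1O | intermediate
11 | 2-(trimethylsilyl)ethyl 4,5-bis[(2-methylbut-3-en-2-yl)oxy]-3,6-dioxocyclohexa-1,4-diene-1-carboxylate | C[Si](C)(C)CCOC(=O)C1=CC(=O)C(OC(C)(C)C=C)=C(OC(C)(C)C=C)C1=O | intermediate (not isolated)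
12 | 2-(trimethylsilyl)ethyl 2,5-dihydroxy-3,4-bis[(2-methylbut-3-en-2-yl)oxy]benzoate | C[Si](C)(C)CCOC(=O)c1cc(O)c(OC(C)(C)C=C)c(OC(C)(C)C=C)c1O | intermediate
13 | 2-(trimethylsilyl)ethyl 5-[(tert-butyldimethylsilyl)oxy]-2-hydroxy-3,4-bis[(2-methylbut-3-en-2-yl)oxy]benzoate | C[Si](C)(C)CCOC(=O)c1cc(O[Si](C)(C)C(C)(C)C)c(OC(C)(C)C=C)c(OC(C)(C)C=C)c1O | intermediate
14 | aryl quinonyl ether: benzoate 13 joined through its 2-oxygen to C7 of the 2,2-dimethyl-6-prenyl-2H-chromene-5,8-dione (achiral) | C[Si](C)(C)CCOC(=O)c1cc(O[Si](C)(C)C(C)(C)C)c(OC(C)(C)C=C)c(OC(C)(C)C=C)c1OC2=C(CC=C(C)C)C(=O)C3=C(OC(C)(C)C=C3)C2=O | intermediate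
15 | 2-(trimethylsilyl)ethyl (3R)-5-[(tert-butyldimethylsilyl)oxy]-2-(chromenequinon-7-yloxy)-3-[(2-methylbut-3-en-2-yl)oxy]-3-(3-methylbut-2-en-1-yl)-4-oxocyclohexa-1,5-diene-1-carboxylate | C=CC(C)(C)O[C@@]1(CC=C(C)C)C(=O)C(O[Si](C)(C)C(C)(C)C)=CC(C(=O)OCC[Si](C)(C)C)=C1OC2=C(CC=C(C)C)C(=O)C3=C(OC(C)(C)C=C3)C2=O | intermediate (not isolated)
16 | 2-(trimethylsilyl)ethyl (1R,3R,6S,7S)-1-(TBS-oxy)-7-(chromenequinon-7-yloxy)-5,5-dimethyl-3-prenyl-2-oxo-4-oxatricyclo[4.3.1.0(3,7)]dec-8-ene-8-carboxylate | C[Si](C)(C)CCOC(=O)C1=C[C@]3(O[Si](C)(C)C(C)(C)C)C[C@H]4C(C)(C)O[C@@](CC=C(C)C)(C3=O)[C@@]14OC5=C(CC=C(C)C)C(=O)C6=C(OC(C)(C)C=C6)C5=O | intermediate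
17 | (1R,3R,6S,7S)-7-(chromenequinon-7-yloxy)-1-hydroxy-5,5-dimethyl-3-prenyl-2-oxo-4-oxatricyclo[4.3.1.0(3,7)]dec-8-ene-8-carboxylic acid | OC(=O)C1=C[C@]3(O)C[C@H]4C(C)(C)O[C@@](CC=C(C)C)(C3=O)[C@@]14OC5=C(CC=C(C)C)C(=O)C6=C(OC(C)(C)C=C6)C5=O | intermediate (not isolated)
18 | CNP0222516.1: spiroketal lactone in which a 1,3-dioxan-4-one links C7 (S, spiro) of (6S)-2,2-dimethyl-6-prenyl-6,7-dihydro-2H-chromene-5,8-dione to O–C7 and C8–C(=O) of the (1R,3R,6S,7S)-1-hydroxy-5,5-dimethyl-3-prenyl-4-oxatricyclo[4.3.1.0(3,7)]dec-8-en-2-one cage | CC(C)=CC[C@H]1C(=O)C2=C(OC(C)(C)C=C2)C(=O)[C@@]12OC(=O)C1=C[C@]3(O)C[C@H]4C(C)(C)O[C@@](CC=C(C)C)(C3=O)[C@@]14O2 | target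

**Totals**
Total steps: 10. Longest linear sequence: 7 (steps 4–10, from 2,3,4-trihydroxybenzoic acid); the A-ring branch (steps 1–3) joins at step 8.

**Three steps most likely to fail**

Step 9 (the proposed new step). Risks are low enantioselectivity (reversible Claisen step, thermal background), catalyst sequestration by the quinone and ester carbonyls, and the regioisomeric "neo" cage from migration of the 3-O-allyl group. Fallback with known chemistry, setting out from 14: heat 14 in DMF at 120 °C, the established uncatalysed Claisen/Diels–Alder cascade for this cage type. This gives 16 together with its mirror image, 2-(trimethylsilyl)ethyl (1S,3S,6R,7R)-1-(TBS-oxy)-7-(chromenequinon-7-yloxy)-5,5-dimethyl-3-prenyl-2-oxo-4-oxatricyclo[4.3.1.0(3,7)]dec-8-ene-8-carboxylate F1. F1 is removed by preparative chiral-phase SFC, and the route is rejoined at 16.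

Step 10. Risks are the wrong diastereomer at the spiro carbon or the adjacent CH if the natural arrangement is not the thermodynamic one, fluoride-induced cyclisation of the prenylquinone, and α-ketol shift of the bridgehead hydroxy ketone.

Step 6. Risks are sluggish Teuber oxidation of the hydrogen-bonded, ester-deactivated salicylate and loss of the electrophilic quinone 11 by hydration or Claisen shift. Fallback setting out from 10: NBS (MeCN, 0 °C) brominates para to the phenol to give 2-(trimethylsilyl)ethyl 5-bromo-2-hydroxy-3,4-bis[(2-methylbut-3-en-2-yl)oxy]benzoate F2. Room-temperature Ni/photoredox C–O coupling with water (NiCl2·glyme, dtbbpy, Ir photocatalyst, quinuclidine, K2CO3, MeCN/H2O, blue LEDs) converts F2 to the hydroquinone without heating the allyl ethers, returning to the route at 12.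

**Further compounds**
F1 | step 9 | 2-(trimethylsilyl)ethyl (1S,3S,6R,7R)-1-(TBS-oxy)-7-(chromenequinon-7-yloxy)-5,5-dimethyl-3-prenyl-2-oxo-4-oxatricyclo[4.3.1.0(3,7)]dec-8-ene-8-carboxylate (enantiomer of 16) | C[Si](C)(C)CCOC(=O)C1=C[C@@]3(O[Si](C)(C)C(C)(C)C)C[C@@H]4C(C)(C)O[C@](CC=C(C)C)(C3=O)[C@]14OC5=C(CC=C(C)C)C(=O)C6=C(OC(C)(C)C=C6)C5=O
F2 | step 6 | 2-(trimethylsilyl)ethyl 5-bromo-2-hydroxy-3,4-bis[(2-methylbut-3-en-2-yl)oxy]benzoate | C[Si](C)(C)CCOC(=O)c1cc(Br)c(OC(C)(C)C=C)c(OC(C)(C)C=C)c1O
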